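## Retrosynthetic overview

1. Sarothralin is reached from its aryl triisopropylsilyl ether by one fluoride step; the acylfilicinic acid ring (the cyclohexadienone with the gem-dimethyl carbon and the isobutyryl group) is the only ring built, and it is built last.
2. That ring is cut into two three-carbon halves for a [3+3] double C-acylation. The ring atoms C(CH3)2–C(=O)–C(acyl) together with the isobutyryl side chain are one symmetrical diketone, 2,6-dimethylheptane-3,5-dione, used as its 1,3-dianion. The ring atoms C(OH)–C(CH2Ar)–C(OH) are a benzylmalonyl unit.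
3. Enabling feature: the phenol oxygen of the benzophenone ring on the carbon between the CH2-bearing carbon and the benzoyl-bearing carbon can close a six-membered lactone (chroman-2-one) onto one malonyl carbonyl. The malonyl unit is therefore carried as that lactone plus a phenyl ester, two aryl esters of an acidic malonyl C–H that can transfer acyl through ketenes; the quaternary C(CH3)2 of the new ring blocks escape to an aromatic 2-pyranone.
4. The lactone phenyl ester comes from a coumarin-3-carboxylic acid (phenyl ester formation, prenylation of the only free OH, conjugate reduction), made from a salicylaldehyde and Meldrum's acid; the aldehyde comes from ortho-formylation of para-silylated 2,4,6-trihydroxybenzophenone.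
5. Ring order: benzophenone arene (bought), then the temporary lactone ring (step 3, cleaved in step 7), then the acylfilicinic acid ring (step 7).

Key step: step 7

Remarks on the chemistry:
- The target has no stereocentre and is drawn as one enol tautomer of a cyclic triketone; all tautomers count as the same compound.
- 2,4,6-Trihydroxybenzophenone and 2,6-dimethylheptane-3,5-dione are taken as purchasable.
- The anionic intermediates of step 7 are listed in their neutral forms, except the dianion.

## Route

Step 1
Reactants: 1 2,4,6-trihydroxybenzophenone; 2 chlorotriisopropylsilane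
Product: 3 (2,6-dihydroxy-4-{[triisopropylsilyl]oxy}phenyl)(phenyl)methanone
Conditions: i-Pr3SiCl (1.05 equiv), imidazole, DMF, 0 °C → rt
Reagents that add atoms: chlorotriisopropylsilane (2), CC(C)[Si](Cl)(C(C)C)C(C)C
Why: Silyl ether formation, in which the para hydroxyl is the only one not hydrogen-bonded to the benzoyl carbonyl and should be the only one taken by the bulky silyl chloride.

Step 2
Reactants: 3 (2,6-dihydroxy-4-{[triisopropylsilyl]oxy}phenyl)(phenyl)methanone; 4 paraformaldehyde
Product: 5 3-benzoyl-2,4-dihydroxy-6-{[triisopropylsilyl]oxy}benzaldehyde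
Conditions: MgCl2, Et3N, (CH2O)n, MeCN, 80 °C; cold 1 M HCl work-up
Reagents that add atoms: paraformaldehyde (4), written as formaldehyde, C=O
Why: Magnesium-mediated ortho-formylation (Casnati–Skattebøl reaction), in which the magnesium phenoxide delivers formaldehyde to the neighbouring ring carbon (the two open positions of 3 are equivalent) and a second formaldehyde oxidises the benzylic alkoxide to the aldehyde.

Step 3
Reactants: 5 3-benzoyl-2,4-dihydroxy-6-{[triisopropylsilyl]oxy}benzaldehyde; 6 Meldrum's acid (2,2-dimethyl-1,3-dioxane-4,6-dione)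
Product: 7 8-benzoyl-7-hydroxy-2-oxo-5-{[triisopropylsilyl]oxy}-2H-chromene-3-carboxylic acid
Conditions: piperidinium acetate (cat.), EtOH, 60 °C
Reagents that add atoms: Meldrum's acid (6), CC1(C)OC(=O)CC(=O)O1
Why: Knoevenagel condensation followed by lactonisation, in which the only free hydroxyl next to the alkylidene (the other neighbour is the silyl ether) opens the dioxanedione with loss of acetone and so fixes the position of the temporary lactone.

Step 4
Reactants: 7 8-benzoyl-7-hydroxy-2-oxo-5-{[triisopropylsilyl]oxy}-2H-chromene-3-carboxylic acid; 8 phenol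
Product: 9 phenyl 8-benzoyl-7-hydroxy-2-oxo-5-{[triisopropylsilyl]oxy}-2H-chromene-3-carboxylate
Conditions: PhOH (3 equiv), N,N'-dicyclohexylcarbodiimide, 4-(dimethylamino)pyridine (cat.), CH2Cl2, 0 °C → rt
Reagents that add atoms: phenol (8), Oc1ccccc1
Why: Steglich esterification, in which the activated acid is taken by the excess phenol while the hydrogen-bonded, vinylogous-acid 7-OH is a much poorer nucleophile.

Step 5
Reactants: 9 phenyl 8-benzoyl-7-hydroxy-2-oxo-5-{[triisopropylsilyl]oxy}-2H-chromene-3-carboxylate; 10 1-bromo-3-methylbut-2-ene (prenyl bromide)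
Product: 11 phenyl 8-benzoyl-7-[(3-methylbut-2-en-1-yl)oxy]-2-oxo-5-{[triisopropylsilyl]oxy}-2H-chromene-3-carboxylate
Conditions: prenyl bromide (1.5 equiv), K2CO3, acetone, 45 °C
Reagents that add atoms: 1-bromo-3-methylbut-2-ene (10), CC(C)=CCBr
Why: Williamson ether synthesis on the only hydroxyl left, which is acidic (vinylogous to the lactone carbonyl) and whose phenoxide should be alkylated at oxygen by the allylic bromide, so the prenyl group can only go to the correct oxygen.

Step 6
Reactants: 11 phenyl 8-benzoyl-7-[(3-methylbut-2-en-1-yl)oxy]-2-oxo-5-{[triisopropylsilyl]oxy}-2H-chromene-3-carboxylate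
Product: 12 phenyl 8-benzoyl-7-[(3-methylbut-2-en-1-yl)oxy]-2-oxo-5-{[triisopropylsilyl]oxy}-3,4-dihydro-2H-chromene-3-carboxylate (racemic at C3)
Conditions: Hantzsch ester (diethyl 2,6-dimethyl-1,4-dihydropyridine-3,5-dicarboxylate, 1.5 equiv), toluene, 80 °C
Reagents that add atoms: none
Why: Transfer hydrogenation (conjugate reduction) of a cyclic alkylidene malonate by the Hantzsch ester, with hydride going to C4 while the diaryl ketone, the phenyl ester and the prenyl alkene are left alone; the new C3 stereocentre is formed racemic, is configurationally labile and is erased in step 7.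

Step 7
Reactants: 12 phenyl 8-benzoyl-7-[(3-methylbut-2-en-1-yl)oxy]-2-oxo-5-{[triisopropylsilyl]oxy}-3,4-dihydro-2H-chromene-3-carboxylate; 13 2,6-dimethylheptane-3,5-dione
Product: 18 4-({3-benzoyl-2-hydroxy-4-[(3-methylbut-2-en-1-yl)oxy]-6-[(triisopropylsilyl)oxy]phenyl}methyl)-3,5-dihydroxy-6,6-dimethyl-2-(2-methylpropanoyl)cyclohexa-2,4-dien-1-one (sarothralin triisopropylsilyl ether), via diketone dianion 14 (not isolated), via lactone ketene 15 (not isolated), via acyl lactone 16 (not isolated), via acyl ketene 17 (not isolated)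
Conditions: 13 (1.3 equiv), NaH then n-BuLi, THF, 0 °C; 12 pre-treated with NaH (1.05 equiv, THF, 0 °C) added slowly at −78 °C, then → rt; cold 1 M HCl work-up
Reagents that add atoms: 2,6-dimethylheptane-3,5-dione (13), CC(C)C(=O)CC(=O)C(C)C
Why: Proposed new method: a [3+3] double C-acylation run as a ketene relay, in which the enolate of 12 expels phenoxide (E1cB) to give lactone ketene 15, the tertiary terminal carbanion of 14 adds to the ketene carbon to give 16 as its enolate, a second E1cB step opens the lactone (the ring phenoxide leaves) to give acyl ketene 17, and the central carbon of the remaining diketone enolate closes onto it, after which proton transfer to the strongly acidic triketone makes the sequence irreversible. The closest known reaction types are the terminal acylation of β-diketone 1,3-dianions by esters, the E1cB (ketene) acyl transfer of aryl malonates and aryl acetoacetates, the cyclocondensation of activated diaryl malonates with 1,3-dinucleophiles, the Effenberger cyclisation of malonyl dichloride with enol ethers and the Claisen cyclisation of 3,5,7-triketo esters to acylphloroglucinols. The one ring closed, the six-membered carbocycle, closes by attack of the endocyclic enolate carbon on the sp carbon of the ketene, a 6-(enolendo)-exo-dig closure (6-exo-trig if the lactone carbonyl is attacked directly). No stereocentre is formed and C3 of 12 becomes sp2. The step needs the terminal carbon to react before the central one and C- over O-acylation in the closure: the dianion reacts first at its terminal carbon, and because that carbon becomes the quaternary C(CH3)2, O-acylation can only give a non-aromatic 6-alkylidene enol lactone that reverts by the same E1cB path, so the C-acylated trione is the sink, and 17 results whichever aryloxide leaves first. The doubly ortho-substituted benzophenone carbonyl is too hindered to compete, the silyl ether removes the last acidic O–H, and the dianion is made with NaH and n-BuLi so that no amine is present to trap the ketenes.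

Step 8
Reactants: 18 sarothralin triisopropylsilyl ether
Product: 19 sarothralin, 4-({3-benzoyl-2,6-dihydroxy-4-[(3-methylbut-2-en-1-yl)oxy]phenyl}methyl)-3,5-dihydroxy-6,6-dimethyl-2-(2-methylpropanoyl)cyclohexa-2,4-dien-1-one
Conditions: tetrabutylammonium fluoride, AcOH, THF, 0 °C
Reagents that add atoms: none
Why: Fluoride-mediated desilylation of an aryl silyl ether para to the benzoyl group, under buffered conditions that should leave the prenyl ether and the enolised triketone untouched.

## Compound list

1 | 2,4,6-trihydroxybenzophenone | O=C(c1ccccc1)c1c(O)cc(O)cc1O | starting material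
2 | chlorotriisopropylsilane | CC(C)[Si](Cl)(C(C)C)C(C)C | starting material
3 | (2,6-dihydroxy-4-{[triisopropylsilyl]oxy}phenyl)(phenyl)methanone | O=C(c1ccccc1)c1c(O)cc(O[Si](C(C)C)(C(C)C)C(C)C)cc1O | intermediate
4 | paraformaldehyde (written as formaldehyde) | C=O | starting material
5 | 3-benzoyl-2,4-dihydroxy-6-{[triisopropylsilyl]oxy}benzaldehyde | O=Cc1c(O)c(C(=O)c2ccccc2)c(O)cc1O[Si](C(C)C)(C(C)C)C(C)C | intermediate
6 | Meldrum's acid (2,2-dimethyl-1,3-dioxane-4,6-dione) | CC1(C)OC(=O)CC(=O)O1 | starting material
7 | 8-benzoyl-7-hydroxy-2-oxo-5-{[triisopropylsilyl]oxy}-2H-chromene-3-carboxylic acid | OC(=O)C1=Cc2c(O[Si](C(C)C)(C(C)C)C(C)C)cc(O)c(C(=O)c3ccccc3)c2OC1=O | intermediate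
8 | phenol | Oc1ccccc1 | starting material
9 | phenyl 8-benzoyl-7-hydroxy-2-oxo-5-{[triisopropylsilyl]oxy}-2H-chromene-3-carboxylate | O=C(Oc1ccccc1)C1=Cc2c(O[Si](C(C)C)(C(C)C)C(C)C)cc(O)c(C(=O)c3ccccc3)c2OC1=O | intermediate
10 | 1-bromo-3-methylbut-2-ene (prenyl bromide) | CC(C)=CCBr | starting material
11 | phenyl 8-benzoyl-7-[(3-methylbut-2-en-1-yl)oxy]-2-oxo-5-{[triisopropylsilyl]oxy}-2H-chromene-3-carboxylate | O=C(Oc1ccccc1)C1=Cc2c(O[Si](C(C)C)(C(C)C)C(C)C)cc(OCC=C(C)C)c(C(=O)c3ccccc3)c2OC1=O | intermediate
12 | phenyl 8-benzoyl-7-[(3-methylbut-2-en-1-yl)oxy]-2-oxo-5-{[triisopropylsilyl]oxy}-3,4-dihydro-2H-chromene-3-carboxylate (racemic) | O=C(Oc1ccccc1)C1Cc2c(O[Si](C(C)C)(C(C)C)C(C)C)cc(OCC=C(C)C)c(C(=O)c3ccccc3)c2OC1=O | intermediate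
13 | 2,6-dimethylheptane-3,5-dione | CC(C)C(=O)CC(=O)C(C)C | starting material
14 | sodium lithium 2,6-dimethyl-3,5-dioxoheptane-2,4-diide (diketone 1,3-dianion) | [Na+].[Li+].CC(C)C(=O)[CH-]C(=O)[C-](C)C | intermediate
15 | 8-benzoyl-7-[(3-methylbut-2-en-1-yl)oxy]-3-(oxomethylidene)-5-{[triisopropylsilyl]oxy}-3,4-dihydro-2H-chromen-2-one (lactone ketene) | O=C=C1Cc2c(O[Si](C(C)C)(C(C)C)C(C)C)cc(OCC=C(C)C)c(C(=O)c3ccccc3)c2OC1=O | intermediate
16 | 8-benzoyl-7-[(3-methylbut-2-en-1-yl)oxy]-5-{[triisopropylsilyl]oxy}-3-(2,2,6-trimethyl-3,5-dioxoheptanoyl)-3,4-dihydro-2H-chromen-2-one (acyl lactone) | CC(C)C(=O)CC(=O)C(C)(C)C(=O)C1Cc2c(O[Si](C(C)C)(C(C)C)C(C)C)cc(OCC=C(C)C)c(C(=O)c3ccccc3)c2OC1=O | intermediate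
17 | 2-({3-benzoyl-2-hydroxy-4-[(3-methylbut-2-en-1-yl)oxy]-6-[(triisopropylsilyl)oxy]phenyl}methyl)-4,4,8-trimethyl-3,5,7-trioxonon-1-en-1-one (acyl ketene) | CC(C)C(=O)CC(=O)C(C)(C)C(=O)C(=C=O)Cc1c(O)c(C(=O)c2ccccc2)c(OCC=C(C)C)cc1O[Si](C(C)C)(C(C)C)C(C)C | intermediate
18 | 4-({3-benzoyl-2-hydroxy-4-[(3-methylbut-2-en-1-yl)oxy]-6-[(triisopropylsilyl)oxy]phenyl}methyl)-3,5-dihydroxy-6,6-dimethyl-2-(2-methylpropanoyl)cyclohexa-2,4-dien-1-one | CC(C)=CCOc1cc(O[Si](C(C)C)(C(C)C)C(C)C)c(CC2=C(O)C(C)(C)C(=O)C(C(=O)C(C)C)=C2O)c(O)c1C(=O)c1ccccc1 | intermediate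
19 | sarothralin | CC(C)=CCOc1cc(O)c(CC2=C(O)C(C)(C)C(=O)C(C(=O)C(C)C)=C2O)c(O)c1C(=O)c1ccccc1 | target

## Step count

Total step count: 8. Longest linear sequence: 8 steps (1 → 19); diketone 13 enters in step 7.

## Steps most likely to fail

**1. Step 7 (Proposed new method).** What may go wrong:
- Metalation of the tertiary C–H of 13 may be incomplete, so that the monoanion starts the sequence at its central carbon and the material drains into a 2-pyranone.
- The first E1cB ionisation of the enolate of 12 may be too slow in THF.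
- The sequence may stall at the acyl lactone or at the O-acylated enol lactone instead of closing at carbon.

The fallback uses known chemistry, sets out from 5 and returns at 18. The acylfilicinic acid ring is made separately and joined through the methylene carbon by an ortho-quinone methide Michael addition. Aldehyde 5 should be O-alkylated with 10 (K2CO3, acetone) at its 4-OH, the 2-OH being held between the formyl and benzoyl carbonyls, to give 3-benzoyl-2-hydroxy-4-[(3-methylbut-2-en-1-yl)oxy]-6-[(triisopropylsilyl)oxy]benzaldehyde F1. NaBH4 (THF/MeOH, 0 °C) should reduce only the formyl group to give the salicyl alcohol {2-hydroxy-3-(hydroxymethyl)-6-[(3-methylbut-2-en-1-yl)oxy]-4-[(triisopropylsilyl)oxy]phenyl}(phenyl)methanone F2. Isobutyrylfilicinic acid F3 would be made from purchased 2,4,6-trihydroxyisobutyrophenone by geminal C-methylation (MeI, NaOMe, MeOH). Warming F2 with F3 (toluene, 80 °C) should dehydrate F2 to the ortho-quinone methide 2-benzoyl-6-methylidene-3-[(3-methylbut-2-en-1-yl)oxy]-5-[(triisopropylsilyl)oxy]cyclohexa-2,4-dien-1-one F4, which should take the nucleophilic ring CH of F3 to give 18. Step 8 then follows unchanged.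

**2. Step 6.** What may go wrong:
- Hydride transfer to C4 may be sluggish, since C4 is shielded by the neighbouring silyloxy group and deactivated by two oxygen donors.
- The phenyl ester may be lost on prolonged heating.

The fallback sets out from 5 and returns at 12, and avoids the C3=C4 double bond altogether. Aldehyde 5 is taken to aldehyde F1 as described above. A three-component reductive alkylation of 6 with F1 and the Hantzsch ester (L-proline cat., EtOH, rt) should give the benzyl Meldrum's acid 5-({3-benzoyl-2-hydroxy-4-[(3-methylbut-2-en-1-yl)oxy]-6-[(triisopropylsilyl)oxy]phenyl}methyl)-2,2-dimethyl-1,3-dioxane-4,6-dione F5. Heating F5 (toluene, 70 °C) should let the free ortho hydroxyl open the dioxanedione with loss of acetone to give 8-benzoyl-7-[(3-methylbut-2-en-1-yl)oxy]-2-oxo-5-{[triisopropylsilyl]oxy}-3,4-dihydro-2H-chromene-3-carboxylic acid F6. Esterification of F6 with 8 (N,N'-dicyclohexylcarbodiimide, CH2Cl2, 0 °C) returns to 12.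

**3. Step 2.** What may go wrong:
- The magnesium phenoxide is tied up in a chelate with the benzoyl oxygen and the reacting carbon is flanked by the silyl ether, so hydroxymethylation may be slow.
- The silyl ether may be lost on long heating with base.

The fallback sets out from 3 and returns at 5. The phenoxide-directed hydroxymethylation–oxidation is replaced by an electrophilic aromatic substitution, the Vilsmeier–Haack formylation (POCl3, DMF, MeCN, 0 °C → rt; aqueous NaOAc), which acylphloroglucinol rings take readily and which needs no free coordination site at the phenoxide. The two open ring positions of 3 are equivalent, so 5 is again the only monoformyl product and no new compound is involved.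

## Further compounds

F1 | step 7 | 3-benzoyl-2-hydroxy-4-[(3-methylbut-2-en-1-yl)oxy]-6-[(triisopropylsilyl)oxy]benzaldehyde | O=Cc1c(O)c(C(=O)c2ccccc2)c(OCC=C(C)C)cc1O[Si](C(C)C)(C(C)C)C(C)C
F2 | step 7 | {2-hydroxy-3-(hydroxymethyl)-6-[(3-methylbut-2-en-1-yl)oxy]-4-[(triisopropylsilyl)oxy]phenyl}(phenyl)methanone | OCc1c(O)c(C(=O)c2ccccc2)c(OCC=C(C)C)cc1O[Si](C(C)C)(C(C)C)C(C)C
F3 | step 7 | isobutyrylfilicinic acid, 3,5-dihydroxy-6,6-dimethyl-2-(2-methylpropanoyl)cyclohexa-2,4-dien-1-one | CC(C)C(=O)C1=C(O)C=C(O)C(C)(C)C1=O
F4 | step 7 | 2-benzoyl-6-methylidene-3-[(3-methylbut-2-en-1-yl)oxy]-5-[(triisopropylsilyl)oxy]cyclohexa-2,4-dien-1-one | C=C1C(=O)C(C(=O)c2ccccc2)=C(OCC=C(C)C)C=C1O[Si](C(C)C)(C(C)C)C(C)C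
F5 | step 6 | 5-({3-benzoyl-2-hydroxy-4-[(3-methylbut-2-en-1-yl)oxy]-6-[(triisopropylsilyl)oxy]phenyl}methyl)-2,2-dimethyl-1,3-dioxane-4,6-dione | CC1(C)OC(=O)C(Cc2c(O)c(C(=O)c3ccccc3)c(OCC=C(C)C)cc2O[Si](C(C)C)(C(C)C)C(C)C)C(=O)O1
F6 | step 6 | 8-benzoyl-7-[(3-methylbut-2-en-1-yl)oxy]-2-oxo-5-{[triisopropylsilyl]oxy}-3,4-dihydro-2H-chromene-3-carboxylic acid | OC(=O)C1Cc2c(O[Si](C(C)C)(C(C)C)C(C)C)cc(OCC=C(C)C)c(C(=O)c3ccccc3)c2OC1=O
F0 | step 2 | none | none
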